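**Selectivity ratio.** I took the ratio κ = 3.29, the summed constants of the two steps that consume J.D over the constant of the step that makes it; it is the selectivity factor of this consecutive scheme.

J 0.32 M; E 12 mM (held); time 30 s

    E ⇌ D, rate k1*(csat - [D]) (k1 = 2.8 s⁻¹, csat = 12 mM)
    J + D → J.D (k2 = 7.3 L mol⁻¹ s⁻¹)
    D + J.D → D.J.D (k3 = 13 L mol⁻¹ s⁻¹)
    D + J.D → L (k4 = 11 L mol⁻¹ s⁻¹)

1. J.D at 30 s, in percent of the J charged
2. concentration of D in solution at 30 s, in percent of saturation

- at the start none of D is dissolved
- run time (flask): 30 s

**Fraction left.** J and J.D meet the same D, so I wrote y, J.D as a fraction of the J charged, against x, the fraction of J left: y = (x − x^κ)/(κ − 1).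

**Which numbers.** The two consuming constants enter y by their sum, so their split could be off without harm. Where x^κ is small, with x held, a relative error in κ counts 1.44 times in y. Since x = exp(−τ), with τ the J-consuming constant times mean D times time, a relative error in τ counts about τ times. With D held at its starting balance, time and saturation concentration count whole in τ, the transfer coefficient by 0.455.

**The number.** The half-life of D by its reaction with J alone, J as charged, 0.30 s, is shorter than the run, so I expected D to stay near its balance of transfer and uptake, 6.54 mM at the start. Holding that gave τ = 1.43, x = 23.9% and y = 10.0%. The balance redone there, with J.D's uptake counted through κ, put D at 67.8% of saturation.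

**The forecast.** The forecast gave y = 10.1% and D at 67.5% of saturation, with “J.D held low because it reacts with D about three times faster than J does”.

**The result.** The simulation of the flask gave y = 10.1% and D at 67.4% of saturation, with 24% of the J charged left; κ on that reading gives 10.1%. For the neighbouring flask charged with 0.80 M of J, the same reckoning gave a balance of 3.89 mM, x = 42.7% and y = 16.0%. The simulation of that flask left 47% of its charged J at 30.0 s, on which κ gives 16.9%, and it held J.D at 16.9% of the J charged.

The constants used here are assumed.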